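**Retrosynthetic overview**
1. The target comes from its tetra-MOM ether by one global acetal cleavage (last step).
2. Key disconnection C3–C4: the ring A formyl carbon is turned into an acyl-anion equivalent by a chiral N-heterocyclic carbene and adds to a tethered α-aryloxy aldehyde (intramolecular aldehyde–aldehyde crossed benzoin). C2 and C3 are both fixed in this step by dynamic kinetic resolution.
3. The dialdehyde comes from O1–C2 ether formation (Mitsunobu) between a ring A phenol aldehyde and a ring B benzylic carbinol, then desilylation and oxidation.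
4. The ring B carbinol comes from resorcinol bis-MOM ether by three successive directed ortho-lithiations (geranyl, prenyl, then addition to a silyloxyacetaldehyde). The ring A piece comes from phloroglucinaldehyde by selective bis-MOM protection.
5. Ring order: rings A and B are bought as arenes; ring C is the only ring formed, in the key step.

Abbreviations: geranyl = (2E)-3,7-dimethylocta-2,6-dien-1-yl; prenyl = 3-methylbut-2-en-1-yl; MOM = methoxymethyl; TBS = tert-butyldimethylsilyl. Flavonoid numbering (O1, C2, C3, C4; rings A, B, C) is used.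

Assumption: cis-2-(pentafluorophenyl)-5a,10b-dihydro-4H,6H-indeno[2,1-b][1,2,4]triazolo[4,3-d][1,4]oxazin-2-ium tetrafluoroborate is used as the enantiomer that delivers the (2R,3R) product; the sense is checked in the first run.

**Route**

Step 1
Reactants: 1 resorcinol
Product: 2 1,3-bis(methoxymethoxy)benzene
Conditions: NaH (2.5 equiv), MOMCl (2.4 equiv), DMF, 0 °C → rt
Reagents that add atoms: chloromethyl methyl ether, COCCl
Why: Williamson-type O-alkylation of the bis-phenoxide by the reactive α-chloro ether gives the bis-acetal, which serves as both protecting group and ortho-directing group; no stereocenter.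

Step 2
Reactants: 2 1,3-bis(methoxymethoxy)benzene; 3 geranyl bromide
Product: 5 2-geranyl-1,3-bis(methoxymethoxy)benzene, via aryllithium 4 (not isolated)
Conditions: n-BuLi (1.1 equiv), THF, 0 °C → rt, 1 h; then CuI (10 mol %), 3, −78 °C → rt
Reagents that add atoms: none
Why: Directed ortho-metalation removes the proton flanked by both MOM ethers, and copper-catalysed SN2 allylation at the primary carbon of the bromide keeps the E olefin.

Step 3
Reactants: 5 2-geranyl-1,3-bis(methoxymethoxy)benzene; 6 prenyl bromide
Product: 8 2-geranyl-1,3-bis(methoxymethoxy)-4-prenylbenzene, via aryllithium 7 (not isolated)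
Conditions: n-BuLi (1.2 equiv), TMEDA (1.2 equiv), THF, 0 °C, 1.5 h; then CuI (10 mol %), 6, −78 °C → rt
Reagents that add atoms: none
Why: A second directed ortho-metalation next to a MOM ether (complex-induced ring deprotonation outruns removal of the benzylic–allylic CH2 proton) is followed by copper-catalysed SN2 prenylation; the two ring positions are equivalent, so one regioisomer results.

Step 4
Reactants: 8 2-geranyl-1,3-bis(methoxymethoxy)-4-prenylbenzene; 9 (tert-butyldimethylsilyloxy)acetaldehyde
Product: 11 racemic 2-(tert-butyldimethylsilyloxy)-1-[3-geranyl-2,4-bis(methoxymethoxy)-5-prenylphenyl]ethanol, via aryllithium 10 (not isolated)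
Conditions: n-BuLi (1.2 equiv), TMEDA (1.2 equiv), THF, 0 °C, 1.5 h; then 9, −78 °C; then H2O
Reagents that add atoms: none
Why: The third directed ortho-metalation takes the only ring C–H left next to a MOM ether, and 1,2-addition to the aldehyde installs the future C2–C3 unit; the carbinol is made racemic on purpose because this center is reset in step 9.

Step 5
Reactants: 12 2,4,6-trihydroxybenzaldehyde
Product: 13 2-hydroxy-4,6-bis(methoxymethoxy)benzaldehyde
Conditions: MOMCl (2.2 equiv), i-Pr2NEt (2.5 equiv), CH2Cl2, 0 °C → rt
Reagents that add atoms: chloromethyl methyl ether, COCCl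
Why: Selective O-alkylation: once the para and one ortho hydroxyl have reacted, the last ortho hydroxyl is held in a hydrogen bond to the formyl group and is not alkylated under amine-base conditions.

Step 6
Reactants: 11 racemic ring B carbinol; 13 2-hydroxy-4,6-bis(methoxymethoxy)benzaldehyde
Product: 14 racemic 2-{2-(tert-butyldimethylsilyloxy)-1-[3-geranyl-2,4-bis(methoxymethoxy)-5-prenylphenyl]ethoxy}-4,6-bis(methoxymethoxy)benzaldehyde
Conditions: PPh3 (1.5 equiv), diisopropyl azodicarboxylate (1.5 equiv), THF, 0 °C → rt
Reagents that add atoms: none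
Why: Mitsunobu etherification: the acidic ortho-formyl phenol protonates the betaine and its phenoxide displaces the benzylic oxyphosphonium, forming the O1–C2 bond; the configuration at this carbon does not matter here.

Step 7
Reactants: 14 racemic silyl ether
Product: 15 racemic 2-{1-[3-geranyl-2,4-bis(methoxymethoxy)-5-prenylphenyl]-2-hydroxyethoxy}-4,6-bis(methoxymethoxy)benzaldehyde
Conditions: Bu4NF (1.2 equiv), AcOH (1.2 equiv), THF, 0 °C → rt
Reagents that add atoms: none
Why: Fluoride cleaves the Si–O bond, and the acetic acid buffer keeps the freed alcohol protonated so that it neither adds to the aryl aldehyde nor triggers a Smiles-type aryl shift; MOM ethers are inert.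

Step 8
Reactants: 15 racemic primary alcohol
Product: 16 racemic 2-{1-[3-geranyl-2,4-bis(methoxymethoxy)-5-prenylphenyl]-2-oxoethoxy}-4,6-bis(methoxymethoxy)benzaldehyde
Conditions: Dess–Martin periodinane (1.3 equiv), NaHCO3, CH2Cl2, 0 °C → rt; used crude
Reagents that add atoms: none
Why: Dess–Martin oxidation (ligand exchange on hypervalent iodine, then elimination) stops at the aldehyde under near-neutral conditions that spare the electron-rich olefins, the acetals and the aryl aldehyde.

Step 9
Reactants: 16 racemic dialdehyde
Product: 18 (2R,3R)-2-[3-geranyl-2,4-bis(methoxymethoxy)-5-prenylphenyl]-3-hydroxy-5,7-bis(methoxymethoxy)-2,3-dihydro-4H-chromen-4-one, via enaminol 17 (not isolated)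
Conditions: cis-2-(pentafluorophenyl)-5a,10b-dihydro-4H,6H-indeno[2,1-b][1,2,4]triazolo[4,3-d][1,4]oxazin-2-ium tetrafluoroborate (20 mol %) of the enantiomeric series that gives (2R,3R)-18, i-Pr2NEt (0.5 equiv), toluene, 23 °C, Ar
Reagents that add atoms: none
Why: Proposed new method: an intramolecular aldehyde–aldehyde crossed benzoin run as a dynamic kinetic resolution; the carbene adds to the ring A aldehyde (the other aldehyde is α-branched and α-aryloxy-substituted, which makes it a poor carbene acceptor but the better electrophile), proton transfer gives the nucleophilic enaminol 17 (acyl-anion equivalent), and this attacks the tethered formyl group on its Si face through a six-membered chair-like transition state with the ring B aryl group equatorial, giving the 2,3-trans ketol; because the α-aryl-α-aryloxy aldehyde center of 16 is racemized by the amine much faster than the ketol C3–H is touched, the chiral carbene can funnel both enantiomers of 16 through the matched (R)-aldehyde to (2R,3R)-18; the closest known reaction types are the triazolium-catalysed enantioselective intramolecular crossed benzoin of salicylaldehyde-derived keto aldehydes to 3-hydroxychroman-4-ones and the chemoselective cross-benzoin in which α-branched α-heteroatom-substituted aldehydes act only as acceptors.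

Step 10
Reactants: 18 tetra-MOM flavanonol
Product: 19 (2R,3R)-2-[3-geranyl-2,4-dihydroxy-5-prenylphenyl]-3,5,7-trihydroxy-2,3-dihydro-4H-chromen-4-one (target)
Conditions: HCl (3 M aq), MeOH, 40 °C; NaHCO3 work-up
Reagents that add atoms: none
Why: Acid-catalysed transacetalization of the four aryl MOM ethers to methanol frees the phenols; dilute acid at moderate temperature leaves the trisubstituted olefins alone, and the 2,3-trans ketol is the thermodynamic diastereomer, so no stereocenter is changed.

**Compound list**

1 | resorcinol (benzene-1,3-diol) | Oc1cccc(O)c1 | starting material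
2 | 1,3-bis(methoxymethoxy)benzene | COCOc1cccc(OCOC)c1 | intermediate
3 | geranyl bromide, (2E)-1-bromo-3,7-dimethylocta-2,6-diene | CC(C)=CCC/C(C)=C/CBr | starting material
4 | [2,6-bis(methoxymethoxy)phenyl]lithium, formed in the flask | [Li]c1c(OCOC)cccc1OCOC | intermediate
5 | 2-geranyl-1,3-bis(methoxymethoxy)benzene | CC(C)=CCC/C(C)=C/Cc1c(OCOC)cccc1OCOC | intermediate
6 | prenyl bromide, 1-bromo-3-methylbut-2-ene | CC(C)=CCBr | starting material
7 | [3-geranyl-2,4-bis(methoxymethoxy)phenyl]lithium, formed in the flask | CC(C)=CCC/C(C)=C/Cc1c(OCOC)ccc([Li])c1OCOC | intermediate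
8 | 2-geranyl-1,3-bis(methoxymethoxy)-4-prenylbenzene | CC(C)=CCC/C(C)=C/Cc1c(OCOC)ccc(CC=C(C)C)c1OCOC | intermediate
9 | (tert-butyldimethylsilyloxy)acetaldehyde | O=CCO[Si](C)(C)C(C)(C)C | starting material
10 | [3-geranyl-2,4-bis(methoxymethoxy)-5-prenylphenyl]lithium, formed in the flask | CC(C)=CCC/C(C)=C/Cc1c(OCOC)c(CC=C(C)C)cc([Li])c1OCOC | intermediate
11 | racemic 2-(tert-butyldimethylsilyloxy)-1-[3-geranyl-2,4-bis(methoxymethoxy)-5-prenylphenyl]ethanol | CC(C)=CCC/C(C)=C/Cc1c(OCOC)c(CC=C(C)C)cc(C(O)CO[Si](C)(C)C(C)(C)C)c1OCOC | intermediate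
12 | 2,4,6-trihydroxybenzaldehyde (phloroglucinaldehyde) | O=Cc1c(O)cc(O)cc1O | starting material
13 | 2-hydroxy-4,6-bis(methoxymethoxy)benzaldehyde | COCOc1cc(O)c(C=O)c(OCOC)c1 | intermediate
14 | racemic 2-{2-(tert-butyldimethylsilyloxy)-1-[3-geranyl-2,4-bis(methoxymethoxy)-5-prenylphenyl]ethoxy}-4,6-bis(methoxymethoxy)benzaldehyde | CC(C)=CCC/C(C)=C/Cc1c(OCOC)c(CC=C(C)C)cc(C(CO[Si](C)(C)C(C)(C)C)Oc2cc(OCOC)cc(OCOC)c2C=O)c1OCOC | intermediate
15 | racemic 2-{1-[3-geranyl-2,4-bis(methoxymethoxy)-5-prenylphenyl]-2-hydroxyethoxy}-4,6-bis(methoxymethoxy)benzaldehyde | CC(C)=CCC/C(C)=C/Cc1c(OCOC)c(CC=C(C)C)cc(C(CO)Oc2cc(OCOC)cc(OCOC)c2C=O)c1OCOC | intermediate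
16 | racemic 2-{1-[3-geranyl-2,4-bis(methoxymethoxy)-5-prenylphenyl]-2-oxoethoxy}-4,6-bis(methoxymethoxy)benzaldehyde | CC(C)=CCC/C(C)=C/Cc1c(OCOC)c(CC=C(C)C)cc(C(C=O)Oc2cc(OCOC)cc(OCOC)c2C=O)c1OCOC | intermediate
17 | enaminol (Breslow intermediate) of (R)-16, formed in the flask: the ring A formyl carbon carries OH and is doubly bonded to C3 of the cis-fused triazolylidene (one enantiomer, drawn without stereodescriptors) | CC(C)=CCC/C(C)=C/Cc1c(OCOC)c(CC=C(C)C)cc([C@H](C=O)Oc2cc(OCOC)cc(OCOC)c2C(O)=C2N(c3c(F)c(F)c(F)c(F)c3F)N=C3COC4Cc5ccccc5C4N23)c1OCOC | intermediate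
18 | (2R,3R)-2-[3-geranyl-2,4-bis(methoxymethoxy)-5-prenylphenyl]-3-hydroxy-5,7-bis(methoxymethoxy)-2,3-dihydro-4H-chromen-4-one | CC(C)=CCC/C(C)=C/Cc1c(OCOC)c(CC=C(C)C)cc([C@H]2Oc3cc(OCOC)cc(OCOC)c3C(=O)[C@@H]2O)c1OCOC | intermediate
19 | (2R,3R)-2-[3-geranyl-2,4-dihydroxy-5-prenylphenyl]-3,5,7-trihydroxy-2,3-dihydro-4H-chromen-4-one | CC(C)=CCC/C(C)=C/Cc1c(O)c(CC=C(C)C)cc([C@H]2Oc3cc(O)cc(O)c3C(=O)[C@@H]2O)c1O | target

**Step count and risks**

Total step count: 10.
Longest linear sequence: 9 steps (steps 1, 2, 3, 4, 6, 7, 8, 9, 10); step 5 is a one-step side branch.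

Three steps most likely to fail:

Step 9 (carbene-catalysed ring closure). The ring A aldehyde has two ortho oxygen substituents and may be a reluctant acyl donor. If the aliphatic aldehyde becomes the donor, or if racemization of 16 is too slow, regiochemistry or enantiomeric purity is lost. A five-membered intramolecular aldol is a further competitor. The fallback sets out from 16 and comes back to the route at 18. Dialdehyde 16 is cyclised with the small achiral carbene from 3-benzyl-5-(2-hydroxyethyl)-4-methylthiazolium chloride and Et3N in ethanol at 60 °C. Under these equilibrating conditions it no longer matters which aldehyde is the donor, because either ketol isomerises through the enediol to the conjugated aryl ketone with the 2,3-trans arrangement. This gives the racemic trans tetra-MOM flavanonol F1. Stereochemistry is then settled by resolution instead of catalyst control: preparative chromatography on an amylose tris(3,5-dimethylphenylcarbamate) phase delivers the (2R,3R) enantiomer, which is 18.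

Step 6 (Mitsunobu etherification). A hindered, very electron-rich secondary benzylic alcohol and a hydrogen-bonded phenol may give elimination or low conversion. The fallback sets out from 8 and comes back to the route at 15. Aryllithium 10, made from 8 as in step 4, is quenched with DMF to give 3-geranyl-2,4-bis(methoxymethoxy)-5-prenylbenzaldehyde F2. Trimethylsulfonium iodide and NaH in DMSO–THF (Corey–Chaykovsky) convert it into racemic 2-[3-geranyl-2,4-bis(methoxymethoxy)-5-prenylphenyl]oxirane F3. Phenol 13 then opens this electron-rich oxirane at the benzylic carbon (LiClO4, MeCN, rt; the SN1-like opening is stabilised by the ortho and para alkoxy groups) and gives alcohol 15 directly. The silyl ether is never made, so compounds 11 and 14 are bypassed.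

Step 10 (global MOM removal). Protic acid can cyclise the prenyl and geranyl chains onto the neighbouring free phenols. The fallback sets out from 18 and comes back to the route at 19. TMSOTf and 2,2'-bipyridyl in MeCN at 0 °C exchange the aryl MOM ethers for aryl silyl ethers under aprotic conditions, and the 3-hydroxyl is silylated as well. This gives the (2R,3R) pentakis(trimethylsilyl) ether F4. Stirring F4 in THF–water with a trace of citric acid at rt hydrolyses all five silyl ethers to 19.

**Further compounds**

F1 | step 9 | racemic trans-18, a 1:1 mixture of (2R,3R)- and (2S,3S)-2-[3-geranyl-2,4-bis(methoxymethoxy)-5-prenylphenyl]-3-hydroxy-5,7-bis(methoxymethoxy)-2,3-dihydro-4H-chromen-4-one | CC(C)=CCC/C(C)=C/Cc1c(OCOC)c(CC=C(C)C)cc([C@H]2Oc3cc(OCOC)cc(OCOC)c3C(=O)[C@@H]2O)c1OCOC.CC(C)=CCC/C(C)=C/Cc1c(OCOC)c(CC=C(C)C)cc([C@@H]2Oc3cc(OCOC)cc(OCOC)c3C(=O)[C@H]2O)c1OCOC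
F2 | step 6 | 3-geranyl-2,4-bis(methoxymethoxy)-5-prenylbenzaldehyde | CC(C)=CCC/C(C)=C/Cc1c(OCOC)c(CC=C(C)C)cc(C=O)c1OCOC
F3 | step 6 | racemic 2-[3-geranyl-2,4-bis(methoxymethoxy)-5-prenylphenyl]oxirane | CC(C)=CCC/C(C)=C/Cc1c(OCOC)c(CC=C(C)C)cc(C2CO2)c1OCOC
F4 | step 10 | (2R,3R)-2-[3-geranyl-5-prenyl-2,4-bis(trimethylsilyloxy)phenyl]-3,5,7-tris(trimethylsilyloxy)-2,3-dihydro-4H-chromen-4-one | CC(C)=CCC/C(C)=C/Cc1c(O[Si](C)(C)C)c(CC=C(C)C)cc([C@H]2Oc3cc(O[Si](C)(C)C)cc(O[Si](C)(C)C)c3C(=O)[C@@H]2O[Si](C)(C)C)c1O[Si](C)(C)C
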